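**Plan**

The ring is numbered as a cyclopent-2-enone: C1 is the carbonyl, C2=C3 the alkene, C4 the acetoxy carbon carrying the carboxyheptyl chain, C5 the pentenyl carbon.
Retrosynthesis: the methyl ester and the acetate come off last; then C1–C2 and C4–C5 are cut together, giving a two-carbon unit (C5–C1, a lithiated chiral enol ether from stannane 13) and a three-carbon unit (C2–C3–C4, terminal ynone 5).
Enabling feature: C1=O and the C4 oxygen are 1,4-related across C2=C3, so the cyclopentenone is the closed form of a 1-hydroxy-4-alkoxypentadienyl cation spanning C5–C1–C2–C3–C4, that is, of an open-chain 2-alkoxydienone.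
Forward: ynone 5 from monomethyl azelate (2 steps); stannane 13 from (2Z)-pent-2-en-1-ol, trichloroethylene and an auxiliary alcohol (3 steps); one flask then joins C1–C2 by conjugate addition and closes C4–C5 by acid-triggered conrotatory 4π electrocyclisation, which builds the only ring; acetylation and lipase hydrolysis finish.
Stereochemistry: the Z alkene is bought in with (2Z)-pent-2-en-1-ol; the C4/C5 relative configuration comes from the conrotation (oxygen trans to pentenyl, E/Z isomers at C2=C3 converging); the absolute configuration comes from the trans-2-phenylcyclohexyl group on the enol ether oxygen, which is shed in the same step.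

Key step: step 6

Assumption: the route is written for the enantiomer of the trans-2-phenylcyclohexyl group that shields the enol ether face whose blocking leads to (4R,5S); both enantiomers of the alcohol are equally available.

**Route**

Step 1
Reactants: 1 monomethyl azelate (9-methoxy-9-oxononanoic acid); 2 bis(trimethylsilyl)acetylene
Product: 4 methyl 9-oxo-11-(trimethylsilyl)undec-10-ynoate, via acid chloride 3 (not isolated)
Conditions: (COCl)2, DMF (cat.), CH2Cl2, 0 → 23 °C; then 2, AlCl3, CH2Cl2, 0 °C
Reagents that add atoms: oxalyl chloride, O=C(Cl)C(Cl)=O (chlorine of 3)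
Why: The acid chloride should acylate the bis-silylalkyne at a silicon-bearing carbon with loss of Me3SiCl (Friedel–Crafts-type ipso acylation of an alkynylsilane), the standard entry to silyl ynones, and the distal methyl ester should be inert to AlCl3 at 0 °C.

Step 2
Reactants: 4 methyl 9-oxo-11-(trimethylsilyl)undec-10-ynoate
Product: 5 methyl 9-oxoundec-10-ynoate
Conditions: Na2B4O7·10H2O (cat.), MeOH/H2O, 23 °C
Reagents that add atoms: none
Why: Borax-buffered methanolysis should cleave the C(sp)–Si bond of the activated silyl ynone (protodesilylation) at a basicity too low for conjugate addition of methanol to the freed terminal ynone.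

Step 3
Reactants: 6 (2Z)-pent-2-en-1-ol
Product: 7 (2Z)-1-bromopent-2-ene
Conditions: PBr3, pyridine (cat.), Et2O, −20 °C
Reagents that add atoms: phosphorus tribromide, BrP(Br)Br
Why: Bromide displacement on the phosphite ester of a primary allylic alcohol at low temperature (SN2) should give the bromide with the Z double bond retained.

Step 4
Reactants: 8 trans-2-phenylcyclohexan-1-ol (enantiomer chosen for the configuration of 16); 9 trichloroethylene; 7 (2Z)-1-bromopent-2-ene
Product: 12 (4Z)-hept-4-en-1-yn-1-yl trans-2-phenylcyclohexyl ether, via dichlorovinyl ether 10 (not isolated), via lithium alkoxyacetylide 11 (not isolated)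
Conditions: KH, THF, 0 °C; 9, 23 °C; n-BuLi (2.5 equiv), −78 → −40 °C; then 7, HMPA, −78 → 23 °C
Reagents that add atoms: n-butyllithium, [Li]CCCC (lithium of 11)
Why: The potassium alkoxide should add to dichloroacetylene formed in situ from trichloroethylene, n-BuLi should turn the dichlorovinyl ether into the lithium alkoxyacetylide by elimination and chlorine–lithium exchange, and SN2 alkylation of this hard acetylide by the primary allylic bromide in HMPA should give the ynol ether with the Z alkene intact (one-pot ynol ether synthesis from an alcohol and trichloroethylene).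

Step 5
Reactants: 12 (4Z)-hept-4-en-1-yn-1-yl trans-2-phenylcyclohexyl ether
Product: 13 tributyl{(1E,4Z)-1-[(trans-2-phenylcyclohexyl)oxy]hepta-1,4-dien-1-yl}stannane
Conditions: Bu3SnH, Pd(PPh3)4 (2 mol %), THF, 0 °C
Reagents that add atoms: tributyltin hydride, CCCC[SnH](CCCC)CCCC
Why: Palladium-catalysed hydrostannation of 1-alkoxyalk-1-ynes is a syn addition that places tin on the oxygen-bearing carbon, which should set the 1E geometry (tin trans to the chain) and leave the isolated Z alkene alone.

Step 6
Reactants: 13 tributyl{(1E,4Z)-1-[(trans-2-phenylcyclohexyl)oxy]hepta-1,4-dien-1-yl}stannane; 5 methyl 9-oxoundec-10-ynoate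
Product: 16 methyl 8-[(1R,5S)-1-hydroxy-4-oxo-5-[(2Z)-pent-2-en-1-yl]cyclopent-2-en-1-yl]octanoate, via vinyllithium 14 (not isolated), via dienyl ether 15 (not isolated)
Conditions: 13, n-BuLi, THF, −78 °C; CuSPh, −78 → −40 °C; 5, −78 °C; then CF3CO2H/H2O (9:1), −78 → 0 °C
Reagents that add atoms: water, O (ketone oxygen of 16); n-butyllithium, [Li]CCCC (lithium of 14)
Why: Proposed new method: tin–lithium exchange on 13 (retention) and transfer to CuSPh should give a phenylthio cuprate that adds 1,4 to ynone 5 and so makes C1–C2, and acidification should give dienyl ether 15, whose O-protonated form is the 1-hydroxy-4-alkoxypentadienyl cation spanning C5–C1–C2–C3–C4; this cation should close by conrotatory 4π electrocyclisation (C4–C5), after which water hydrolyses the ring oxocarbenium ion at C1 to the ketone and releases alcohol 8. The closest known reaction types are the conjugate addition of α-alkoxyvinyl cuprates (acyl anion equivalents) to enones and ynones, the Piancatelli rearrangement of 5-alkyl-2-furylcarbinols, which passes through the same kind of cation, and the one-flask cationic cyclopentannulation of lithiated allenyl ethers that carry an expendable chiral alkoxy group; new is that the cation is assembled from two open-chain pieces. The single ring closes in the 4π-conrotatory mode (five carbons, four electrons) and not as an enolate aldol, so the regiochemistry is fixed by the enol ether: only C5 can bond to C4, and the chain CH2 next to C4 cannot compete. C4 and C5 are set together: conrotation of the U-shaped cation with the pentenyl CH2 outside (fixed by the 1E geometry of 13) and the C4 oxygen outside should place hydroxyl trans to pentenyl, as in the rearrangement of 5-alkylfurylcarbinols, and the phenyl ring of the auxiliary should shield one face of the C5=C1 enol ether so that C4 bonds to C5 on the open face, which fixes the sense of conrotation and hence the absolute configuration. The step needs the E and Z isomers of 15 at C2=C3 to converge, which rotation about C2–C3 in the delocalised cation allows because only the U-shaped rotamer can close, and it needs O-protonation and closure to outrun C-protonation of the enol ether, which the electron-poor character of C5 (terminus of a dienone) and the low temperature should secure.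

Step 7
Reactants: 16 methyl 8-[(1R,5S)-1-hydroxy-4-oxo-5-[(2Z)-pent-2-en-1-yl]cyclopent-2-en-1-yl]octanoate
Product: 17 methyl 8-[(1R,5S)-1-acetoxy-4-oxo-5-[(2Z)-pent-2-en-1-yl]cyclopent-2-en-1-yl]octanoate
Conditions: Ac2O, Sc(OTf)3 (cat.), MeCN, −20 °C
Reagents that add atoms: acetic anhydride, CC(=O)OC(C)=O
Why: Lewis-acid-catalysed O-acylation with acetic anhydride should acetylate the hindered tertiary alcohol at low temperature without base, so that C5 (alpha to the ketone) is not epimerised and C4 keeps its configuration because no C–O bond is broken.

Step 8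
Reactants: 17 methyl 8-[(1R,5S)-1-acetoxy-4-oxo-5-[(2Z)-pent-2-en-1-yl]cyclopent-2-en-1-yl]octanoate
Product: 18 8-[(1R,5S)-1-acetoxy-4-oxo-5-[(2Z)-pent-2-en-1-yl]cyclopent-2-en-1-yl]octanoic acid (CNP0348716.4)
Conditions: Candida antarctica lipase B (immobilised), phosphate buffer pH 7.0/acetone, 30 °C
Reagents that add atoms: water, O
Why: A lipase (carboxylic ester hydrolase) should hydrolyse the unhindered terminal methyl ester at pH 7 and leave the tertiary acetate, which such enzymes do not accept, the enone and the epimerisable C5 centre untouched, as is usual for base-sensitive cyclopentenone fatty acid esters.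

**Compound list**

1 | monomethyl azelate (9-methoxy-9-oxononanoic acid) | COC(=O)CCCCCCCC(=O)O | starting material
2 | bis(trimethylsilyl)acetylene | C[Si](C)(C)C#C[Si](C)(C)C | starting material
3 | methyl 9-chloro-9-oxononanoate | COC(=O)CCCCCCCC(=O)Cl | intermediate
4 | methyl 9-oxo-11-(trimethylsilyl)undec-10-ynoate | COC(=O)CCCCCCCC(=O)C#C[Si](C)(C)C | intermediate
5 | methyl 9-oxoundec-10-ynoate | COC(=O)CCCCCCCC(=O)C#C | intermediate
6 | (2Z)-pent-2-en-1-ol | CC/C=C\CO | starting material
7 | (2Z)-1-bromopent-2-ene | CC/C=C\CBr | intermediate
8 | trans-2-phenylcyclohexan-1-ol (one enantiomer; hand of the auxiliary not drawn here or in 10–15 and F2) | OC1CCCCC1c1ccccc1 | starting material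
9 | trichloroethylene | ClC=C(Cl)Cl | starting material
10 | (E)-1,2-dichloroethenyl trans-2-phenylcyclohexyl ether | Cl/C=C(/Cl)OC1CCCCC1c1ccccc1 | intermediate
11 | lithium 2-[(trans-2-phenylcyclohexyl)oxy]ethynide | [Li]C#COC1CCCCC1c1ccccc1 | intermediate
12 | (4Z)-hept-4-en-1-yn-1-yl trans-2-phenylcyclohexyl ether | CC/C=C\CC#COC1CCCCC1c1ccccc1 | intermediate
13 | tributyl{(1E,4Z)-1-[(trans-2-phenylcyclohexyl)oxy]hepta-1,4-dien-1-yl}stannane | CC/C=C\C/C=C(\OC1CCCCC1c1ccccc1)[Sn](CCCC)(CCCC)CCCC | intermediate
14 | {(1Z,4Z)-1-[(trans-2-phenylcyclohexyl)oxy]hepta-1,4-dien-1-yl}lithium | CC/C=C\C/C=C(\OC1CCCCC1c1ccccc1)[Li] | intermediate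
15 | methyl (10Z,12Z,15Z)-9-oxo-12-[(trans-2-phenylcyclohexyl)oxy]octadeca-10,12,15-trienoate (reactive isomer shown; the 10E isomer formed with it converges through the same cation) | CC/C=C\C/C=C(\OC1CCCCC1c1ccccc1)/C=C\C(=O)CCCCCCCC(=O)OC | intermediate
16 | methyl 8-[(1R,5S)-1-hydroxy-4-oxo-5-[(2Z)-pent-2-en-1-yl]cyclopent-2-en-1-yl]octanoate | CC/C=C\C[C@@H]1C(=O)C=C[C@@]1(CCCCCCCC(=O)OC)O | intermediate
17 | methyl 8-[(1R,5S)-1-acetoxy-4-oxo-5-[(2Z)-pent-2-en-1-yl]cyclopent-2-en-1-yl]octanoate | CC/C=C\C[C@@H]1C(=O)C=C[C@@]1(CCCCCCCC(=O)OC)OC(C)=O | intermediate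
18 | 8-[(1R,5S)-1-acetoxy-4-oxo-5-[(2Z)-pent-2-en-1-yl]cyclopent-2-en-1-yl]octanoic acid | CC/C=C\C[C@@H]1C(=O)C=C[C@@]1(CCCCCCCC(=O)O)OC(C)=O | target

**Count and risks**

Total steps: 8. Longest linear sequence: 6 (steps 3, 4, 5, 6, 7, 8).

Step 6 (proposed new method). What may go wrong: carbon protonation of the enol ether before ring closure, which would lose both the regiocontrol and the auxiliary; incomplete E-to-Z convergence at C2=C3; weak facial bias of the auxiliary or scrambling of which C4 substituent turns outward. Fallback, from 5 and 13, returning at 16: the two bonds are made in separate operations of known type. Ynone 5 is hydroiodinated (NaI, AcOH, 23 °C) to methyl (10Z)-11-iodo-9-oxoundec-10-enoate F1, which fixes the C2=C3 geometry. Stille coupling of F1 with stannane 13 (Pd2(dba)3, AsPh3, CuI, DMF, 23 °C) gives dienyl ether 15 as an isolated, geometrically defined compound. Compound 15 is then closed on its own under the conditions of the Piancatelli rearrangement (Dy(OTf)3, aqueous MeCN), for which this cation is the accepted intermediate, to give 16.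

Step 5. What may go wrong: delivery of tin to the carbon remote from oxygen, or migration of the skipped alkene on the palladium hydride. Fallback, from 12, returning at 14: hydrogen iodide made in situ (TMSCl, NaI, H2O, MeCN, −40 °C) adds across the ynol ether, iodide attacking the ketenium ion from the side of the smaller C2 substituent, to give (1E,4Z)-1-iodo-1-[(trans-2-phenylcyclohexyl)oxy]hepta-1,4-diene F2. Iodine–lithium exchange (t-BuLi, 2 equiv, THF, −78 °C) gives vinyllithium 14 directly, which enters step 6 at the cuprate stage.

Step 8. What may go wrong: slow turnover of the lipophilic substrate, with creeping loss of the tertiary acetate or epimerisation at C5 during long incubation. Fallback, from 16, returning at 18: the order is reversed and the ester is cleaved chemically at the alcohol stage. Me3SnOH (1,2-dichloroethane, 70 °C) converts 16 into 8-[(1R,5S)-1-hydroxy-4-oxo-5-[(2Z)-pent-2-en-1-yl]cyclopent-2-en-1-yl]octanoic acid F3. Acetylation of F3 (Ac2O, Sc(OTf)3, MeCN, −20 °C; aqueous work-up hydrolyses the mixed anhydride at the carboxyl group) gives 18.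

**Further compounds**

F1 | step 6 | methyl (10Z)-11-iodo-9-oxoundec-10-enoate | COC(=O)CCCCCCCC(=O)/C=C\I
F2 | step 5 | (1E,4Z)-1-iodo-1-[(trans-2-phenylcyclohexyl)oxy]hepta-1,4-diene | CC/C=C\C/C=C(\OC1CCCCC1c1ccccc1)I
F3 | step 8 | 8-[(1R,5S)-1-hydroxy-4-oxo-5-[(2Z)-pent-2-en-1-yl]cyclopent-2-en-1-yl]octanoic acid | CC/C=C\C[C@@H]1C(=O)C=C[C@@]1(CCCCCCCC(=O)O)O
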